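The earlier runs and the new flask were generated by integration with made-up constants, and the scatter is random.

The north-east run is the south-west flask, the one asked about, diluted from 10 mM to 6.7 mM of Z, with equivalents and loading unchanged, so the charges of Z, Q and L drop together.

all flasks: L 0.5 mol%

|  | Z | Q | remark |
|---|---|---|---|
| south-west | 10 mM | 1.1 equiv | the very flask that is asked about, followed so far |
| north-east | 6.7 mM | 1.1 equiv | run made earlier |
| flask | 10 mM | 1.10 equiv |  |

- south-west (time / s: J / %): 10.0: 1.4; 12.0: 2.5; 30.0: 5.3; 80.0: 14.0
- north-east (time / min: J / %): 1.00: 8.4; 2.00: 16.3; 3.00: 23.1; 4.00: 29.5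

(standard deviation of a reading: 0.3 percentage points)

- apparent order in L when 10% of the Z are converted (percent change of the rate of making J for one percent more L charged)

Near 10% conversion, the readings give J made at 1.04 mM min⁻¹ in the south-west flask and 0.529 mM min⁻¹ in the north-east run. I call the power of concentration that carries one rate to the other, with the three charges scaled together, the dilution order, n = 1.70. It is the order in L plus m, the combined order in Z and Q, reckoned on the Z left.

In the north-east run, the mean Z left falls to 0.839 of its value between the stretch up to 2.00 min and the stretch from there to 4.00 min, while the rate read falls to 0.810 of its value. So m reads 1.21, leaving 0.491 for L.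

The weak link is m: it rests on a gap of 3.1 percentage points between two stretches, with a scatter of 0.3 points on each reading. So I reforge it from the symmetric case, where each L turns over by itself and the order in L is 1. That case asks for a gap of 1.9 points, which the scatter does not clearly exclude. The mean of the two orders for L is my estimate, 0.746.

The forecast says 1, within 0.6 to 1.4, higher than mine, on the ground that “normal first-order catalysis is plausible”.

The simulation gives 0.87.

    D → G (k = 1.80 s⁻¹)
    G → L + J (k = 8.60 s⁻¹)
    2 E ⇌ X, settled at all times (K = 31000 L mol⁻¹)
    Z + L → E (k = 95.0 L mol⁻¹ s⁻¹)
    Q + E → D (k = 160 L mol⁻¹ s⁻¹)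

In the south-west flask, X, which counts as two, holds 14.2% of the catalyst at 0.400 min and 15.0% at 2.00 min. Taking 0.87 from n leaves m = 0.821. Applied to the Z left from 10% conversion to a converted fraction of 0.7, that m gives a rate ratio of 0.406, and the south-west flask's rate at that fraction, reached at 9.35 min, stands at 0.42 of its rate at 10% conversion.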